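The numbers in the tables are calculated for an exercise, noise included.

You want to know what the blue flask holds at 80 min and which remedy brings the most target in the 40 min after it.

| setting | blue | green | flask |
|---|---|---|---|
| substrate | 1.5 M | 1.5 M | 1.5 M |
| catalyst | 3 mM | 2 mM | 3.0 mM |
| temperature | 100 °C | 106 °C | 100 °C |
| remark | the very flask that is asked about, followed so far | run made earlier |  |
| time |  |  | 80 min |

- blue (time / min: target / %, substrate / %): 12.0: 22.5, 2.1; 25.0: 24.6, 0; 40.0: 25.4, 1.5; 50.0: 25.8, 0.1; 60.0: 25.9, 0.6
- green (time / min: target / %, substrate / %): 2.00: 15.4, 2.2; 4.00: 23.3, 2.2; 6.00: 28.1, 2.1; 8.00: 27.5, 3.6; 10.0: 30.5, 1.9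

(readings scatter by 1 percentage point)

- Tuesday's: at 80 min take out 90 % of the target then present, then wait 40 min
- Saturday's: at 80 min raise the temperature by 25 K, then wait 40 min
- Wednesday's: at 80 min add catalyst, 100 % of the amount charged, then wait 40 min
- Monday's: change nothing and wait 40 min more

- what is taken out of target is counted as made
- additions bring no volume worth counting

1. target, in percent of the substrate first charged, at 80 min
2. the remedy with the largest gain of target, or "none" below 2 percentage points (Tuesday's / Saturday's / Wednesday's / Monday's / none)
3. target present, with what was taken out counted in, in percent of the substrate first charged, after Tuesday's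
4. target present, with what was taken out counted in, in percent of the substrate first charged, after Wednesday's

My ledger for the substrate charged to the blue flask runs as follows.

- Free substrate averages 0.860 % of the charge over the blue readings, so the first entry is small.
- Blue target moves 0.5 percentage points over its last readings, less than the scatter. I therefore read a plateau, which is thermodynamic control, and define the plateau share, the part of the material in the flask standing as target at one temperature, as 25.7 %. That is my "now".
- The books close on an unseen pool of 73.4 %, which I assume can return to target.
- Tuesday's removes 23.1 % and keeps 76.9 % in the flask. Putting that back through the share gives 19.8 % present, so 42.9 % counted, a gain of 17 points. The blue target readings were level by 40.0 min, about the wait allowed.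
- Wednesday's should change nothing. The green flask had less catalyst and ran hotter, and its last target reading stands higher, so these two runs give no sign that less catalyst lowers the level, and I keep 25.7 % and a gain below 2 points. Monday's also stays at 25.7 %.
- Saturday's needs the odds of target against the rest. Carrying them from blue through green's last reading, a long extrapolation, gives a share of 48.3 %. That is a gain of 23 points, the largest of the options.

The forecast, reading “a temperature-dependent equilibrium”, gave 26 % (25.4 % to 26.8 %), 43.3 % after Tuesday's, 26.2 % after Wednesday's, and Saturday's as the best remedy.

The blue flask stands at 25.5 %, and Saturday's is best, gaining 22 points against 17 points for Tuesday's. At 80.0 min the pool proves to be isomer of the product, 73.3 % of the charge. With 25.5 % as the share, the Tuesday ledger gives 42.5 %; the flask gives 42.5 %, and 25.5 % after Wednesday's.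

    substrate + catalyst ⇌ target + catalyst, rate k1*[substrate]*[catalyst] forward; the back reaction follows from the equilibrium constant (K = 21.0, k = 32.4 M⁻¹ min⁻¹, Ea = 69.0 kJ mol⁻¹, ΔH = 4.00 kJ mol⁻¹)
    target ⇌ isomer of the product (K = 2.88, k = 0.139 min⁻¹, Ea = 102 kJ mol⁻¹, ΔH = −50.0 kJ mol⁻¹)
    isomer of the product ⇌ substrate (k = 0.145 min⁻¹, Ea = 109 kJ mol⁻¹)
    (constants at 100 °C)

A further flask with 0.0075 M of catalyst keeps the blue temperature, so the share says 25.5 %. The computed result is 25.5 %.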